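## Retrosynthetic overview

1. The quinone comes last, by Teuber oxidation of a 4-naphthol after global deprotection; the 23-membered ansa ring is closed at C11–C12 by intramolecular Nozaki–Hiyama–Kishi addition of a Z-alkenyl iodide to the C5 aryl aldehyde, then oxidation to the Z-enone.
2. The seco compound arises by joining an N-aryl methacrylamide (naphthalene fragment) to the terminal vinyl group of the chain fragment through a new amide-directed alkenyl C–H/alkene dehydrogenative coupling (C17–C18 bond, 16Z,18E diene).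
3. Chain fragment: Evans syn-aldol (C27, C28) and acyl-transfer lactonisation; proline cross-aldol (C25, C26); C20–C24 from double anti-crotylation of 2-methylpropane-1,3-diol, whose two vinyl ends are told apart by iodoetherification.
4. Naphthalene fragment: Stobbe condensation and cyclisation of 2,4-bis(benzyloxy)-3-methylbenzaldehyde, C5 formylation, Curtius rearrangement.
5. Ring order: naphthalene ring A (benzannulation onto ring B), then the δ-lactone, then the macrolactam ring, then the quinone.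

Assumption: the nine starting materials (1, 3, 12, 16, 17, 23, 26, 27, 35) and all reagents are bought; atom labels are C1–C8 for the naphthalene (N on C2, ketone carbon C11 on C5), C15 for the amide carbonyl, C16–C29 along the ansa chain ending at the enone α-carbon C12, and C34a for the lactone carbonyl.

## Route

**Naphthalene fragment**

Step 1
Reactants: 1 2,4-dihydroxy-3-methylbenzaldehyde
Product: 2 2,4-bis(benzyloxy)-3-methylbenzaldehyde
Conditions: BnBr, K2CO3, DMF, 60 °C
Reagents that add atoms: benzyl bromide, BrCc1ccccc1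
Why: Williamson ether synthesis; both phenols, the chelated ortho one included, are alkylated under these conditions.

Step 2
Reactants: 2 2,4-bis(benzyloxy)-3-methylbenzaldehyde; 3 diethyl succinate
Product: 4 (E)-4-[2,4-bis(benzyloxy)-3-methylphenyl]-3-(ethoxycarbonyl)but-3-enoic acid
Conditions: KOtBu, tBuOH, reflux; aq. HCl
Reagents that add atoms: none
Why: Stobbe condensation; the succinate enolate adds to the aldehyde and the lactone intermediate opens to the E half-ester, with the aryl group cis to the CH2CO2H arm needed for ring closure.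

Step 3
Reactants: 4 (E)-4-[2,4-bis(benzyloxy)-3-methylphenyl]-3-(ethoxycarbonyl)but-3-enoic acid
Product: 6 ethyl 4-acetoxy-6,8-bis(benzyloxy)-7-methyl-2-naphthoate, via naphthol ester 5 (not isolated)
Conditions: Ac2O, NaOAc, 140 °C
Reagents that add atoms: acetic anhydride, CC(=O)OC(C)=O
Why: Stobbe benzannulation; the mixed anhydride acylates the only free ortho carbon (intramolecular Friedel–Crafts type), and the resulting naphthol is O-acetylated, giving ring A with acetate at C4 and ester at C2.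

Step 4
Reactants: 6 ethyl 4-acetoxy-6,8-bis(benzyloxy)-7-methyl-2-naphthoate
Product: 8 ethyl 4-acetoxy-6,8-bis(benzyloxy)-5-formyl-7-methyl-2-naphthoate, via chloro(methoxy)methyl arene 7 (not isolated)
Conditions: Cl2CHOMe, AgOTf, CH2Cl2, −78 to 0 °C; aq. NaHCO3
Reagents that add atoms: dichloromethyl methyl ether, COC(Cl)Cl; water, O
Why: Rieche formylation (electrophilic aromatic substitution); C5 is ortho and para to the two benzyloxy groups while ring A is deactivated by ester and acetate, and AgOTf activation at low temperature spares the benzyl ethers.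

Step 5
Reactants: 8 ethyl 4-acetoxy-6,8-bis(benzyloxy)-5-formyl-7-methyl-2-naphthoate
Product: 10 ethyl 4,6,8-tris(benzyloxy)-5-formyl-7-methyl-2-naphthoate, via free 4-naphthol 9 (not isolated)
Conditions: K2CO3, EtOH, rt; then BnBr, DMF, 50 °C
Reagents that add atoms: benzyl bromide, BrCc1ccccc1
Why: transesterification of the aryl acetate followed by Williamson benzylation of the freed naphthoxide puts one protecting group on all three phenols.

Step 6
Reactants: 10 ethyl 4,6,8-tris(benzyloxy)-5-formyl-7-methyl-2-naphthoate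
Product: 11 4,6,8-tris(benzyloxy)-5-formyl-7-methyl-2-naphthoic acid
Conditions: LiOH, THF–H2O, rt; aq. HCl
Reagents that add atoms: lithium hydroxide, [Li+].[OH-]
Why: saponification; the non-enolisable aldehyde and the benzyl ethers are inert.

Step 7
Reactants: 11 4,6,8-tris(benzyloxy)-5-formyl-7-methyl-2-naphthoic acid; 12 methacrylic acid
Product: 15 N-[4,6,8-tris(benzyloxy)-5-formyl-7-methylnaphthalen-2-yl]-2-methylprop-2-enamide, via acyl azide 13 (not isolated), via isocyanate 14 (not isolated)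
Conditions: (PhO)2P(O)N3, Et3N, toluene, rt then 80 °C; then 12, iPr2NEt, DMF, rt
Reagents that add atoms: diphenylphosphoryl azide, [N-]=[N+]=NP(=O)(Oc1ccccc1)Oc1ccccc1
Why: Curtius rearrangement gives the aryl isocyanate, which condenses with the methacrylate anion through a mixed carbamic anhydride that loses CO2 (isocyanate–carboxylic acid amidation).

**Acyl unit for C28–C29–C12**

Step 8
Reactants: 16 ethyltriphenylphosphonium iodide; 17 3-[(tert-butyldimethylsilyl)oxy]propanal
Product: 21 (Z)-tert-butyl[(4-iodopent-3-en-1-yl)oxy]dimethylsilane, via ethylidene ylide 18 (not isolated), via iodoethyl phosphonium iodide 19 (not isolated), via iodo ylide 20 (not isolated)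
Conditions: 16, n-BuLi, THF, 0 °C; I2, −78 °C; NaN(SiMe3)2, −78 °C; then 17, −78 to −20 °C
Reagents that add atoms: iodine, II
Why: Stork–Zhao-type iodo-Wittig olefination; the unstabilised α-iodo ylide gives the Z-2-iodoalkene (iodine cis to the chain) under kinetic control.

Step 9
Reactants: 21 (Z)-tert-butyl[(4-iodopent-3-en-1-yl)oxy]dimethylsilane
Product: 22 (Z)-4-iodopent-3-enoic acid
Conditions: CrO3, H2SO4, acetone–H2O, 0 °C
Reagents that add atoms: water, O
Why: Jones oxidation; aqueous acid cleaves the primary silyl ether and the alcohol is oxidised through the aldehyde hydrate to the acid without touching the alkenyl iodide.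

Step 10
Reactants: 22 (Z)-4-iodopent-3-enoic acid; 23 (R)-4-benzyl-1,3-oxazolidin-2-one
Product: 25 (R)-4-benzyl-3-[(Z)-4-iodopent-3-enoyl]-1,3-oxazolidin-2-one, via mixed pivalic anhydride 24 (not isolated)
Conditions: tBuCOCl, Et3N, THF, −20 °C; then 23, LiCl, rt
Reagents that add atoms: none
Why: mixed-anhydride N-acylation of the oxazolidinone under the mild LiCl/Et3N protocol, which avoids conjugation of the β,γ-alkene.

**Chain fragment**

Step 11
Reactants: 26 2-methylpropane-1,3-diol; 27 but-3-en-2-yl acetate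
Product: 28 (3R,4R,6R,7R)-3,5,7-trimethylnona-1,8-diene-4,6-diol
Conditions: [Ir(cod)Cl]2 (5 mol%), (R)-SEGPHOS (10 mol%), 4-cyano-3-nitrobenzoic acid (20 mol%), Cs2CO3 (40 mol%), 27 (4 equiv), THF, 70 °C
Reagents that add atoms: none
Why: iridium-catalysed transfer-hydrogenative double anti-crotylation (Krische type); each alcohol terminus is dehydrogenated to the aldehyde and adds the crotyl iridium species through a chair transition state (anti Me/OH), and the ligand fixes both carbinols in the same sense to give the pseudo-C2 stereopentad C20–C24 (the antipodal ligand would give the enantiomer).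

Step 12
Reactants: 28 (3R,4R,6R,7R)-3,5,7-trimethylnona-1,8-diene-4,6-diol
Product: 29 6-[(2R)-but-3-en-2-yl]-2-(iodomethyl)-3,5-dimethyloxan-4-ol
Conditions: I2, NaHCO3, MeCN, 0 °C
Reagents that add atoms: iodine, II
Why: 6-exo iodoetherification; only attack of the C21 hydroxyl on the C25 vinyl group passes through a chair with a single axial substituent (the other mode needs an all-cis ring), so the C19 vinyl group is kept; the new C25 centre is of no consequence.

Step 13
Reactants: 29 6-[(2R)-but-3-en-2-yl]-2-(iodomethyl)-3,5-dimethyloxan-4-ol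
Product: 30 6-[(2R)-but-3-en-2-yl]-3,5-dimethyl-2-methylideneoxan-4-ol
Conditions: DBU, toluene, 80 °C
Reagents that add atoms: none
Why: E2 dehydroiodination of the primary iodide gives the exocyclic enol ether, as in the preparation of 5-enopyranosides.

Step 14
Reactants: 30 6-[(2R)-but-3-en-2-yl]-3,5-dimethyl-2-methylideneoxan-4-ol
Product: 31 6-[(2R)-but-3-en-2-yl]-4-hydroxy-3,5-dimethyloxan-2-one
Conditions: O3 (1.0 equiv, Sudan Red 7B end point), pyridine, CH2Cl2, −78 °C; then Me2S
Reagents that add atoms: ozone, [O-][O+]=O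
Why: ozonolysis; the electron-rich 1,1-disubstituted enol ether reacts far faster with ozone than the monosubstituted, inductively deactivated C18=C19 vinyl group, giving the lactone and formaldehyde.

Step 15
Reactants: 31 6-[(2R)-but-3-en-2-yl]-4-hydroxy-3,5-dimethyloxan-2-one
Product: 32 3,5-dihydroxy-N-methoxy-N,2,4,6-tetramethyloct-7-enamide
Conditions: MeNH(OMe)·HCl, AlMe3, CH2Cl2, 0 °C to rt
Reagents that add atoms: N,O-dimethylhydroxylamine hydrochloride, CNOC.Cl
Why: Weinreb aminolysis of the lactone by the aluminium amide opens the ring without epimerising C24.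

Step 16
Reactants: 32 3,5-dihydroxy-N-methoxy-N,2,4,6-tetramethyloct-7-enamide
Product: 33 N-methoxy-N,2,4,6-tetramethyl-3,5-bis(triethylsilyloxy)oct-7-enamide
Conditions: Et3SiOTf, 2,6-lutidine, CH2Cl2, −78 to 0 °C
Reagents that add atoms: triethylsilyl trifluoromethanesulfonate, CC[Si](CC)(CC)OS(=O)(=O)C(F)(F)F
Why: silylation with the silyl triflate caps both hindered secondary hydroxyls and prevents relactonisation.

Step 17
Reactants: 33 N-methoxy-N,2,4,6-tetramethyl-3,5-bis(triethylsilyloxy)oct-7-enamide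
Product: 34 2,4,6-trimethyl-3,5-bis(triethylsilyloxy)oct-7-enal
Conditions: iBu2AlH, THF, −78 °C
Reagents that add atoms: none
Why: hydride reduction of the Weinreb amide stops at the chelated tetrahedral intermediate, which releases the C25 aldehyde on work-up.

Step 18
Reactants: 34 2,4,6-trimethyl-3,5-bis(triethylsilyloxy)oct-7-enal; 35 propanal
Product: 36 3-hydroxy-2,4,6,8-tetramethyl-5,7-bis(triethylsilyloxy)dec-9-enal
Conditions: D-proline (20 mol%), 35 by syringe pump, DMF, 4 °C
Reagents that add atoms: none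
Why: proline-catalysed direct cross-aldol (enamine catalysis, Houk–List transition state); the D-proline enamine of propanal adds to the α-branched acceptor to give the anti aldol with C25 R and C26 R, the catalyst sense matching the Felkin preference of C24.

Step 19
Reactants: 36 3-hydroxy-2,4,6,8-tetramethyl-5,7-bis(triethylsilyloxy)dec-9-enal
Product: 37 2,4,6,8-tetramethyl-5,7-bis(triethylsilyloxy)-3-(trimethylsilyloxy)dec-9-enal
Conditions: Me3SiCl, imidazole, CH2Cl2, 0 °C
Reagents that add atoms: chlorotrimethylsilane, C[Si](C)(C)Cl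
Why: silylation gives a labile C25 ether that blocks retro-aldol and hemiacetal formation and can later be removed in the presence of the triethylsilyl ethers.

Step 20
Reactants: 37 2,4,6,8-tetramethyl-5,7-bis(triethylsilyloxy)-3-(trimethylsilyloxy)dec-9-enal; 25 (R)-4-benzyl-3-[(Z)-4-iodopent-3-enoyl]-1,3-oxazolidin-2-one
Product: 39 Evans aldol adduct (N-acyl oxazolidinone with C27 OH and C28 Z-2-iodoprop-1-enyl), via dibutylboron dienolate 38 (not isolated)
Conditions: 25, Bu2BOTf, iPr2NEt, CH2Cl2, −78 to 0 °C; then 37, −78 to 0 °C; pH 7 buffer, MeOH, H2O2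
Reagents that add atoms: none
Why: Evans syn-aldol; the Z boron dienolate reacts at its α-carbon through a Zimmerman–Traxler chair in which the (R)-benzyl auxiliary dictates the enolate face, setting C27 (S) and C28 (R) syn and keeping the Z alkenyl iodide.

Step 21
Reactants: 39 Evans aldol adduct
Product: 41 C25–C34a δ-lactone with free C27 hydroxyl, via hydroxy imide 40 (not isolated)
Conditions: PPTS, MeOH–CH2Cl2, 0 °C to rt; then toluene, 50 °C
Reagents that add atoms: none
Why: acid-catalysed methanolysis removes only the trimethylsilyl ether, and the freed C25 hydroxyl attacks the imide carbonyl (intramolecular acyl transfer) to give the all-equatorial δ-lactone with loss of the auxiliary.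

Step 22
Reactants: 41 C25–C34a δ-lactone with free C27 hydroxyl
Product: 42 chain fragment (C27 triethylsilyl ether of 41)
Conditions: Et3SiOTf, 2,6-lutidine, CH2Cl2, −78 °C
Reagents that add atoms: triethylsilyl trifluoromethanesulfonate, CC[Si](CC)(CC)OS(=O)(=O)C(F)(F)F
Why: low-temperature silylation protects the β-hydroxyl without β-elimination.

**Fragment union and endgame**

Step 23
Reactants: 15 N-[4,6,8-tris(benzyloxy)-5-formyl-7-methylnaphthalen-2-yl]-2-methylprop-2-enamide; 42 chain fragment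
Product: 43 seco (16Z,18E)-dienamide carrying the C5 aldehyde and the C12 alkenyl iodide
Conditions: [Cp*RhCl2]2 (5 mol%), AgSbF6 (20 mol%), Cu(OAc)2 (2.2 equiv), 1,2-dichloroethane, 60 °C; 15 (1.5 equiv)
Reagents that add atoms: none
Why: Proposed new method: amide-directed dehydrogenative alkenyl C–H/alkene cross-coupling of an N-aryl methacrylamide with an unactivated, α-branched terminal alkene as a fragment union; the amide carbonyl directs concerted metalation–deprotonation by the cationic trivalent Cp*Rh carboxylate at the β-C–H cis to C=O (five-membered rhodacycle, which fixes 16Z), the vinyl group of 42 inserts with Rh at C19 and the new C17–C18 bond at the CH2 terminus, syn β-hydride elimination of a C18–H (conjugation-driven, whereas the tertiary C20–H would have to eclipse the C21 silyloxy branch) gives the 18E diene, and Cu(OAc)2 returns monovalent rhodium to the trivalent state; the closest known reaction type is the rhodium- or ruthenium-catalysed oxidative olefination of acrylamides with acrylates and styrenes that gives (Z,E)-dienamides, here extended to an unactivated aliphatic alkene in a complex setting.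

Step 24
Reactants: 43 seco (16Z,18E)-dienamide
Product: 44 macrocyclic C11 carbinol
Conditions: CrCl2 (20 equiv), NiCl2 (1 mol% of Cr), DMSO–THF, rt, 1 mM, slow addition
Reagents that add atoms: none
Why: Nozaki–Hiyama–Kishi reaction; zerovalent nickel inserts into the alkenyl iodide with retention, transmetalates to chromium, and the alkenylchromium species adds intramolecularly to the aryl aldehyde under high dilution, keeping the Z geometry (both C11 epimers serve the next step).

Step 25
Reactants: 44 macrocyclic C11 carbinol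
Product: 45 protected macrocyclic Z-enone
Conditions: Dess–Martin periodinane, NaHCO3, CH2Cl2, 0 °C to rt
Reagents that add atoms: none
Why: Dess–Martin oxidation of the hindered allylic–benzylic alcohol under buffered, non-basic conditions, which avoids enolisation at C28 and leaves the ring-constrained Z-enone intact.

Step 26
Reactants: 45 protected macrocyclic Z-enone
Product: 47 fully deprotected 4-naphthol macrolactam, via tri-TES triphenol 46 (not isolated)
Conditions: BCl3, C6HMe5, CH2Cl2, −78 °C; then MeOH, −78 to 20 °C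
Reagents that add atoms: none
Why: Lewis-acid debenzylation with pentamethylbenzene as benzyl-cation scavenger frees the three phenols at −78 °C, and the HCl/MeOH formed on quench solvolyses the three triethylsilyl ethers.

Step 27
Reactants: 47 fully deprotected 4-naphthol macrolactam
Product: 48 CNP0507423.4
Conditions: K2[ON(SO3)2], KH2PO4 buffer (pH 6), acetone–H2O, 0 °C
Reagents that add atoms: potassium nitrosodisulfonate, [K+].[K+].[O]N(S(=O)(=O)[O-])S(=O)(=O)[O-]
Why: Teuber oxidation; the 4-naphthol with a free para position (C1) is oxidised by two equivalents of the nitroxyl radical to the 1,4-quinone, while the ring B phenols have no free ortho or para site.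

## Compound list

1 | 2,4-dihydroxy-3-methylbenzaldehyde | O=Cc1ccc(O)c(C)c1O | starting material
2 | 2,4-bis(benzyloxy)-3-methylbenzaldehyde | O=Cc1ccc(OCc2ccccc2)c(C)c1OCc1ccccc1 | intermediate
3 | diethyl succinate | CCOC(=O)CCC(=O)OCC | starting material
4 | (E)-4-[2,4-bis(benzyloxy)-3-methylphenyl]-3-(ethoxycarbonyl)but-3-enoic acid | CCOC(=O)/C(CC(=O)O)=C/c1ccc(OCc2ccccc2)c(C)c1OCc1ccccc1 | intermediate
5 | ethyl 6,8-bis(benzyloxy)-4-hydroxy-7-methyl-2-naphthoate | CCOC(=O)c1cc(O)c2cc(OCc3ccccc3)c(C)c(OCc3ccccc3)c2c1 | intermediate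
6 | ethyl 4-acetoxy-6,8-bis(benzyloxy)-7-methyl-2-naphthoate | CCOC(=O)c1cc(OC(C)=O)c2cc(OCc3ccccc3)c(C)c(OCc3ccccc3)c2c1 | intermediate
7 | ethyl 4-acetoxy-6,8-bis(benzyloxy)-5-[chloro(methoxy)methyl]-7-methyl-2-naphthoate | CCOC(=O)c1cc(OC(C)=O)c2c(C(Cl)OC)c(OCc3ccccc3)c(C)c(OCc3ccccc3)c2c1 | intermediate
8 | ethyl 4-acetoxy-6,8-bis(benzyloxy)-5-formyl-7-methyl-2-naphthoate | CCOC(=O)c1cc(OC(C)=O)c2c(C=O)c(OCc3ccccc3)c(C)c(OCc3ccccc3)c2c1 | intermediate
9 | ethyl 6,8-bis(benzyloxy)-5-formyl-4-hydroxy-7-methyl-2-naphthoate | CCOC(=O)c1cc(O)c2c(C=O)c(OCc3ccccc3)c(C)c(OCc3ccccc3)c2c1 | intermediate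
10 | ethyl 4,6,8-tris(benzyloxy)-5-formyl-7-methyl-2-naphthoate | CCOC(=O)c1cc(OCc2ccccc2)c2c(C=O)c(OCc3ccccc3)c(C)c(OCc3ccccc3)c2c1 | intermediate
11 | 4,6,8-tris(benzyloxy)-5-formyl-7-methyl-2-naphthoic acid | OC(=O)c1cc(OCc2ccccc2)c2c(C=O)c(OCc3ccccc3)c(C)c(OCc3ccccc3)c2c1 | intermediate
12 | methacrylic acid | CC(=C)C(=O)O | starting material
13 | 4,6,8-tris(benzyloxy)-5-formyl-7-methyl-2-naphthoyl azide | [N-]=[N+]=NC(=O)c1cc(OCc2ccccc2)c2c(C=O)c(OCc3ccccc3)c(C)c(OCc3ccccc3)c2c1 | intermediate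
14 | 4,6,8-tris(benzyloxy)-5-formyl-7-methylnaphthalen-2-yl isocyanate | O=C=Nc1cc(OCc2ccccc2)c2c(C=O)c(OCc3ccccc3)c(C)c(OCc3ccccc3)c2c1 | intermediate
15 | N-[4,6,8-tris(benzyloxy)-5-formyl-7-methylnaphthalen-2-yl]-2-methylprop-2-enamide | C=C(C)C(=O)Nc1cc(OCc2ccccc2)c2c(C=O)c(OCc3ccccc3)c(C)c(OCc3ccccc3)c2c1 | intermediate
16 | ethyltriphenylphosphonium iodide | CC[P+](c1ccccc1)(c1ccccc1)c1ccccc1.[I-] | starting material
17 | 3-[(tert-butyldimethylsilyl)oxy]propanal | O=CCCO[Si](C)(C)C(C)(C)C | starting material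
18 | ethylidenetriphenylphosphorane | CC=P(c1ccccc1)(c1ccccc1)c1ccccc1 | intermediate
19 | (1-iodoethyl)triphenylphosphonium iodide | CC(I)[P+](c1ccccc1)(c1ccccc1)c1ccccc1.[I-] | intermediate
20 | (1-iodoethylidene)triphenylphosphorane | CC(I)=P(c1ccccc1)(c1ccccc1)c1ccccc1 | intermediate
21 | (Z)-tert-butyl[(4-iodopent-3-en-1-yl)oxy]dimethylsilane | C/C(I)=C/CCO[Si](C)(C)C(C)(C)C | intermediate
22 | (Z)-4-iodopent-3-enoic acid | C/C(I)=C/CC(=O)O | intermediate
23 | (R)-4-benzyl-1,3-oxazolidin-2-one | O=C1N[C@H](Cc2ccccc2)CO1 | starting material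
24 | (Z)-4-iodopent-3-enoic pivalic anhydride | C/C(I)=C/CC(=O)OC(=O)C(C)(C)C | intermediate
25 | (R)-4-benzyl-3-[(Z)-4-iodopent-3-enoyl]-1,3-oxazolidin-2-one | C/C(I)=C/CC(=O)N1[C@H](Cc2ccccc2)COC1=O | intermediate
26 | 2-methylpropane-1,3-diol | CC(CO)CO | starting material
27 | but-3-en-2-yl acetate (racemic) | CC(OC(C)=O)C=C | starting material
28 | (3R,4R,6R,7R)-3,5,7-trimethylnona-1,8-diene-4,6-diol (C18–C25 with C20–C24 set; C22 becomes stereogenic once the ends differ) | C=C[C@@H](C)[C@@H](O)[C@@H](C)[C@H](O)[C@H](C)C=C | intermediate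
29 | 6-[(2R)-but-3-en-2-yl]-2-(iodomethyl)-3,5-dimethyloxan-4-ol (ring O is O21, ring C2 is C25, 2,6-cis; C20–C24 as in 28) | C=C[C@@H](C)[C@@H]1[C@@H](C)[C@H](O)[C@H](C)[C@H](CI)O1 | intermediate
30 | 6-[(2R)-but-3-en-2-yl]-3,5-dimethyl-2-methylideneoxan-4-ol (C20–C24 as in 28) | C=C[C@@H](C)[C@@H]1[C@@H](C)[C@H](O)[C@H](C)C(=C)O1 | intermediate
31 | 6-[(2R)-but-3-en-2-yl]-4-hydroxy-3,5-dimethyloxan-2-one (C25 carbonyl lactonised on O21; C20–C24 as in 28) | C=C[C@@H](C)[C@@H]1[C@@H](C)[C@H](O)[C@H](C)C(=O)O1 | intermediate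
32 | 3,5-dihydroxy-N-methoxy-N,2,4,6-tetramethyloct-7-enamide (C20–C24 as in 28) | C=C[C@@H](C)[C@@H](O)[C@@H](C)[C@H](O)[C@H](C)C(=O)N(C)OC | intermediate
33 | N-methoxy-N,2,4,6-tetramethyl-3,5-bis(triethylsilyloxy)oct-7-enamide | C=C[C@@H](C)[C@@H](O[Si](CC)(CC)CC)[C@@H](C)[C@H](O[Si](CC)(CC)CC)[C@H](C)C(=O)N(C)OC | intermediate
34 | 2,4,6-trimethyl-3,5-bis(triethylsilyloxy)oct-7-enal (C25 aldehyde) | C=C[C@@H](C)[C@@H](O[Si](CC)(CC)CC)[C@@H](C)[C@H](O[Si](CC)(CC)CC)[C@H](C)C=O | intermediate
35 | propanal | CCC=O | starting material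
36 | 3-hydroxy-2,4,6,8-tetramethyl-5,7-bis(triethylsilyloxy)dec-9-enal (C27 aldehyde; C25 and C26 anti) | C=C[C@@H](C)[C@@H](O[Si](CC)(CC)CC)[C@@H](C)[C@H](O[Si](CC)(CC)CC)[C@H](C)[C@@H](O)[C@@H](C)C=O | intermediate
37 | 2,4,6,8-tetramethyl-5,7-bis(triethylsilyloxy)-3-(trimethylsilyloxy)dec-9-enal | C=C[C@@H](C)[C@@H](O[Si](CC)(CC)CC)[C@@H](C)[C@H](O[Si](CC)(CC)CC)[C@H](C)[C@@H](O[Si](C)(C)C)[C@@H](C)C=O | intermediate
38 | Z dibutylboron dienolate of 25 | CCCCB(CCCC)O/C(=C\C=C(\C)I)N1[C@H](Cc2ccccc2)COC1=O | intermediate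
39 | Evans aldol adduct: N-acyl (R)-4-benzyloxazolidin-2-one with C28 (Z-2-iodoprop-1-enyl) and C27 (OH) syn, C25 OSiMe3, C21 and C23 OSiEt3, C19 vinyl | C=C[C@@H](C)[C@@H](O[Si](CC)(CC)CC)[C@@H](C)[C@H](O[Si](CC)(CC)CC)[C@H](C)[C@@H](O[Si](C)(C)C)[C@@H](C)[C@H](O)[C@@H](/C=C(/C)I)C(=O)N1[C@H](Cc2ccccc2)COC1=O | intermediate
40 | C25 hydroxy imide (39 without the trimethylsilyl group) | C=C[C@@H](C)[C@@H](O[Si](CC)(CC)CC)[C@@H](C)[C@H](O[Si](CC)(CC)CC)[C@H](C)[C@@H](O)[C@@H](C)[C@H](O)[C@@H](/C=C(/C)I)C(=O)N1[C@H](Cc2ccccc2)COC1=O | intermediate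
41 | δ-lactone (O25–C34a) with 3-[(Z)-2-iodoprop-1-enyl], 4-hydroxy and 5-methyl all trans, carrying the C18–C24 bis(triethylsilyloxy) side chain | C=C[C@@H](C)[C@@H](O[Si](CC)(CC)CC)[C@@H](C)[C@H](O[Si](CC)(CC)CC)[C@H](C)[C@H]1OC(=O)[C@H](/C=C(/C)I)[C@@H](O)[C@@H]1C | intermediate
42 | chain fragment: C27 triethylsilyl ether of 41 | C=C[C@@H](C)[C@@H](O[Si](CC)(CC)CC)[C@@H](C)[C@H](O[Si](CC)(CC)CC)[C@H](C)[C@H]1OC(=O)[C@H](/C=C(/C)I)[C@@H](O[Si](CC)(CC)CC)[C@@H]1C | intermediate
43 | seco compound: (16Z,18E)-dienamide of the tris(benzyloxy) 5-formylnaphthylamine with the lactone alkenyl iodide chain | C/C(C(=O)Nc1cc(OCc2ccccc2)c2c(C=O)c(OCc3ccccc3)c(C)c(OCc3ccccc3)c2c1)=C/C=C/[C@@H](C)[C@@H](O[Si](CC)(CC)CC)[C@@H](C)[C@H](O[Si](CC)(CC)CC)[C@H](C)[C@H]1OC(=O)[C@H](/C=C(/C)I)[C@@H](O[Si](CC)(CC)CC)[C@@H]1C | intermediate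
44 | macrocyclic C11 carbinol (both C11 epimers), tris(benzyl) tris(triethylsilyl) protected | C/C1=C/C=C/[C@@H](C)[C@@H](O[Si](CC)(CC)CC)[C@@H](C)[C@H](O[Si](CC)(CC)CC)[C@H](C)[C@H]2OC(=O)[C@H](/C=C(/C)C(O)c3c(OCc4ccccc4)c(C)c(OCc4ccccc4)c4cc(cc(OCc5ccccc5)c34)NC1=O)[C@@H](O[Si](CC)(CC)CC)[C@@H]2C | intermediate
45 | protected macrocyclic Z-enone (C11 ketone) | C/C1=C/C=C/[C@@H](C)[C@@H](O[Si](CC)(CC)CC)[C@@H](C)[C@H](O[Si](CC)(CC)CC)[C@H](C)[C@H]2OC(=O)[C@H](/C=C(/C)C(=O)c3c(OCc4ccccc4)c(C)c(OCc4ccccc4)c4cc(cc(OCc5ccccc5)c34)NC1=O)[C@@H](O[Si](CC)(CC)CC)[C@@H]2C | intermediate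
46 | tri-TES triphenol (45 without the three benzyl groups) | C/C1=C/C=C/[C@@H](C)[C@@H](O[Si](CC)(CC)CC)[C@@H](C)[C@H](O[Si](CC)(CC)CC)[C@H](C)[C@H]2OC(=O)[C@H](/C=C(/C)C(=O)c3c(O)c(C)c(O)c4cc(cc(O)c34)NC1=O)[C@@H](O[Si](CC)(CC)CC)[C@@H]2C | intermediate
47 | fully deprotected 4,6,8-trihydroxynaphthalene macrolactam (hydroquinone-level precursor with C1–H) | C/C1=C/C=C/[C@@H](C)[C@@H](O)[C@@H](C)[C@H](O)[C@H](C)[C@H]2OC(=O)[C@H](/C=C(/C)C(=O)c3c(O)c(C)c(O)c4cc(cc(O)c34)NC1=O)[C@@H](O)[C@@H]2C | intermediate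
48 | CNP0507423.4 | C/C1=C/C=C/[C@@H](C)[C@@H](O)[C@@H](C)[C@H](O)[C@H](C)[C@H]2OC(=O)[C@H](/C=C(/C)C(=O)c3c(O)c(C)c(O)c4c3C(=O)C=C(NC1=O)C4=O)[C@@H](O)[C@@H]2C | target

## Step count and risks

Total step count: 27. Longest linear sequence: 17 steps (steps 11–27, from 26).

Three steps most likely to fail:

Step 23 (the proposed new C–H/alkene coupling). The unactivated, branched alkene may insert slowly or give the deconjugated isomer by β-hydride elimination toward C20. The fallback uses known chemistry and changes the bond formed from C17–C18 to C18=C19. It sets out from 14 (made from 11 as in step 7) and from 42 and comes back at 43. Still–Gennari olefination of acrolein with ethyl 2-[bis(2,2,2-trifluoroethoxy)phosphoryl]propanoate (KN(SiMe3)2, 18-crown-6, THF, −78 °C) gives ethyl (2Z)-2-methylpenta-2,4-dienoate F1. Hydrolysis with LiOH gives (2Z)-2-methylpenta-2,4-dienoic acid F2. Isocyanate 14 is then condensed with F2 (iPr2NEt, DMF) in place of 12 to give N-[4,6,8-tris(benzyloxy)-5-formyl-7-methylnaphthalen-2-yl]-(2Z)-2-methylpenta-2,4-dienamide F3. Olefin cross-metathesis of F3 with 42 (second-generation Hoveyda–Grubbs catalyst RuCl2(H2IMes)(=CH-C6H4-2-OiPr), CH2Cl2, 40 °C) forms the 18E olefin with loss of ethene and gives 43.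

Step 24 (Nozaki–Hiyama–Kishi macrocyclisation onto a doubly flanked aryl aldehyde). The fallback moves the ring closure from C11–C12 to C18=C19. It sets out from 42 and the dienamide F3 described above and comes back at 44. Intermolecular Nozaki–Hiyama–Kishi coupling of 42 with F3 (CrCl2, NiCl2 cat., DMSO, rt) gives the open-chain C11 carbinol with terminal diene and C19 vinyl group F4. Ring-closing metathesis (second-generation Grubbs catalyst RuCl2(H2IMes)(PCy3)(=CHPh), toluene, 1 mM, 60 °C) then closes the macrocycle to 44.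

Step 14 (ozonolysis of the enol ether in the presence of the C18=C19 vinyl group). The fallback replaces ozone by epoxidation and glycol cleavage; it sets out from 30 and comes back at 31. Dimethyldioxirane in acetone (−78 to 0 °C, then water) epoxidises only the enol ether, and the spiro-epoxide opens to the hemiketal diol 6-[(2R)-but-3-en-2-yl]-2-(hydroxymethyl)-3,5-dimethyloxane-2,4-diol F5. Its 1,2-diol is cleaved with NaIO4 (THF–H2O) to lactone 31.

Further compounds
F1 | step 23 | ethyl (2Z)-2-methylpenta-2,4-dienoate | C/C(C(=O)OCC)=C/C=C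
F2 | step 23 | (2Z)-2-methylpenta-2,4-dienoic acid | C/C(C(=O)O)=C/C=C
F3 | step 23 | N-[4,6,8-tris(benzyloxy)-5-formyl-7-methylnaphthalen-2-yl]-(2Z)-2-methylpenta-2,4-dienamide | C/C(C(=O)Nc1cc(OCc2ccccc2)c2c(C=O)c(OCc3ccccc3)c(C)c(OCc3ccccc3)c2c1)=C/C=C
F4 | step 24 | open-chain C11 carbinol (both epimers) from 42 and F3, with terminal (2Z)-dienamide and C19 vinyl group | C=C[C@@H](C)[C@@H](O[Si](CC)(CC)CC)[C@@H](C)[C@H](O[Si](CC)(CC)CC)[C@H](C)[C@H]1OC(=O)[C@H](/C=C(/C)C(O)c2c(OCc3ccccc3)c(C)c(OCc3ccccc3)c3cc(NC(=O)/C(C)=C\C=C)cc(OCc4ccccc4)c23)[C@@H](O[Si](CC)(CC)CC)[C@@H]1C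
F5 | step 14 | 6-[(2R)-but-3-en-2-yl]-2-(hydroxymethyl)-3,5-dimethyloxane-2,4-diol | C=C[C@@H](C)[C@@H]1[C@@H](C)[C@H](O)[C@H](C)C(O)(CO)O1
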